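**Retrosynthetic overview**

1. Naming: rings A (2-methyl-4,6-dihydroxyphenyl) and B sit on the left ketone, rings C and D (4-hydroxy-2-methoxy-6-methylphenyl) on the right ketone; rings B and C are numbered C1 (bridge CH2), C2 (OMe), C3 (H), C4 (OH), C5 (aroyl), C6 (OH).
2. Feature: ring C atoms C1, C2(OMe), C3(H), C4(OH), C5(aroyl), C6(OH) are, in this order, C3, C4(OMe), C5, C6, the side-chain CH2 and the lactone carbon C2 of a 3-benzyl-4-methoxy-6-(aroylmethyl)-2-pyrone, and the only methyl ether of ring C lies para to the aroyl carbon.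
3. Last disconnections: the five benzyl ethers (hydrogenolysis), then ring C back to that pyrone by breaking C5–C6 (methanolysis of the lactone, then Claisen closure); ring C is the only ring built and it is formed last.
4. Pyrone: the side chain comes from the lithiated 6-methyl group plus the ring D aldehyde, then oxidation; the C3–CH2 bond comes from triacetic acid lactone plus the ring B aldehyde by reductive Knoevenagel alkylation, then O-methylation.
5. Left half: ring A aldehyde plus a ring B aryllithium (lithiation between two MOM ethers of 5-methoxyresorcinol), oxidation, then MOM removal so that the free-phenolic ring B is formylated selectively before benzylation; rings A, B and D are bought as arenes.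

Key step: step 14

**Remarks on the chemistry**

- Abbreviations used in names: LB = 2,4-bis(benzyloxy)-3-[2,4-bis(benzyloxy)-6-methylbenzoyl]-6-methoxybenzyl (the protected left-half benzyl group, rings A and B); DAr = 4-(benzyloxy)-2-methoxy-6-methylphenyl (protected ring D).
- The target has no stereocentre. The two secondary carbinols formed on the way (steps 3 and 12) are racemic and are oxidised in the next step.
- In the ring-opened ester of the key step the ester and the diketone chain are cis on the enol ether double bond; by the CIP rules this is the 2E isomer.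
- Assumption: 5-methoxyresorcinol, 2,4-dihydroxy-6-methylbenzaldehyde and triacetic acid lactone are taken as purchasable.

**Route**

Step 1
Reactants: 1 5-methoxyresorcinol
Product: 2 1-methoxy-3,5-bis(methoxymethoxy)benzene
Conditions: MOMCl (2.5 eq), iPr2NEt, CH2Cl2, 0 °C to rt
Reagents that add atoms: chloromethyl methyl ether, COCCl
Why: Williamson-type O-alkylation of both phenols by the reactive α-chloro ether installs the two MOM groups that later direct the lithiation.

Step 2
Reactants: 3 2,4-dihydroxy-6-methylbenzaldehyde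
Product: 4 2,4-bis(benzyloxy)-6-methylbenzaldehyde
Conditions: BnBr (2.5 eq), K2CO3, DMF, 60 °C
Reagents that add atoms: benzyl bromide, BrCc1ccccc1
Why: Williamson etherification in DMF at 60 °C should alkylate the free 4-hydroxyl and also the hydrogen-bonded 2-hydroxyl.

Step 3
Reactants: 2 1-methoxy-3,5-bis(methoxymethoxy)benzene; 4 2,4-bis(benzyloxy)-6-methylbenzaldehyde
Product: 6 (±)-[2,4-bis(benzyloxy)-6-methylphenyl][4-methoxy-2,6-bis(methoxymethoxy)phenyl]methanol, via aryllithium 5 (not isolated)
Conditions: 2 (1.2 eq), n-BuLi (1.1 eq), THF, 0 °C, 1 h; then 4, −78 °C to rt; H2O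
Reagents that add atoms: n-butyllithium, [Li]CCCC (lithium, held only in 5)
Why: Directed ortho-metalation should take place at the carbon flanked by the two OMOM groups rather than next to the weaker OMe director, and the aryllithium then adds 1,2 to the non-enolisable aldehyde to give the racemic carbinol, whose stereocentre is removed in step 4.

Step 4
Reactants: 6 (±)-[2,4-bis(benzyloxy)-6-methylphenyl][4-methoxy-2,6-bis(methoxymethoxy)phenyl]methanol
Product: 7 [2,4-bis(benzyloxy)-6-methylphenyl][4-methoxy-2,6-bis(methoxymethoxy)phenyl]methanone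
Conditions: Dess–Martin periodinane (1.5 eq), NaHCO3, CH2Cl2, rt
Reagents that add atoms: none
Why: Dess–Martin oxidation of a secondary diarylcarbinol is dependable for tetra-ortho-substituted benzophenones, and the bicarbonate buffer protects the MOM acetals.

Step 5
Reactants: 7 [2,4-bis(benzyloxy)-6-methylphenyl][4-methoxy-2,6-bis(methoxymethoxy)phenyl]methanone
Product: 8 [2,4-bis(benzyloxy)-6-methylphenyl](2,6-dihydroxy-4-methoxyphenyl)methanone
Conditions: 3 M aq HCl, MeOH/THF, 45 °C
Reagents that add atoms: none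
Why: Acid-catalysed acetal exchange with methanol should free both ring B phenols, while the benzyl ethers and the hindered ketone are inert to dilute acid.

Step 6
Reactants: 8 [2,4-bis(benzyloxy)-6-methylphenyl](2,6-dihydroxy-4-methoxyphenyl)methanone
Product: 10 3-[2,4-bis(benzyloxy)-6-methylbenzoyl]-2,4-dihydroxy-6-methoxybenzaldehyde, via iminium chloride 9 (not isolated)
Conditions: POCl3 (1.3 eq), DMF (3 eq), MeCN, 0 °C to rt; then H2O, 40 °C
Reagents that add atoms: N,N-dimethylformamide, CN(C)C=O (formyl carbon; its NMe2 group stays only in 9); water, O (formyl oxygen); phosphoryl chloride, O=P(Cl)(Cl)Cl (chloride counter-ion of 9 only)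
Why: In this Vilsmeier–Haack formylation the two equivalent free carbons of the free-phenolic ring B (each ortho or para to three oxygens) should react much faster than the dibenzylated, acyl-deactivated ring A, and the first formyl group deactivates ring B against a second.

Step 7
Reactants: 10 3-[2,4-bis(benzyloxy)-6-methylbenzoyl]-2,4-dihydroxy-6-methoxybenzaldehyde
Product: 11 2,4-bis(benzyloxy)-3-[2,4-bis(benzyloxy)-6-methylbenzoyl]-6-methoxybenzaldehyde (LB-CHO)
Conditions: BnBr (3 eq), K2CO3, Bu4NI (cat.), DMF, 60 °C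
Reagents that add atoms: benzyl bromide, BrCc1ccccc1
Why: Williamson etherification of both chelated phenols; the two carbonyl groups lower the carbon nucleophilicity of the phenoxide, so O-alkylation should prevail over C-benzylation.

Step 8
Reactants: 11 2,4-bis(benzyloxy)-3-[2,4-bis(benzyloxy)-6-methylbenzoyl]-6-methoxybenzaldehyde; 12 triacetic acid lactone (4-hydroxy-6-methyl-2H-pyran-2-one)
Product: 14 3-LB-4-hydroxy-6-methyl-2H-pyran-2-one, via Knoevenagel alkylidene dione 13 (not isolated)
Conditions: L-proline (20 mol %), Hantzsch ester (1.2 eq), CH2Cl2/EtOH, 40 °C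
Reagents that add atoms: none
Why: Organocatalytic three-component reductive alkylation, in which proline-catalysed Knoevenagel condensation at lactone C3 is followed by conjugate hydride transfer from the dihydropyridine to the alkylidene dione before a second lactone can add.

Step 9
Reactants: 14 3-LB-4-hydroxy-6-methyl-2H-pyran-2-one
Product: 15 3-LB-4-methoxy-6-methyl-2H-pyran-2-one
Conditions: Me2SO4 (1.3 eq), K2CO3, acetone, reflux
Reagents that add atoms: dimethyl sulfate, COS(=O)(=O)OC
Why: O-methylation of the vinylogous acid with dimethyl sulfate and carbonate in acetone, conditions that favour the 4-methoxy-2-pyrone over the isomeric 2-methoxy-4-pyrone.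

Step 10
Reactants: 3 2,4-dihydroxy-6-methylbenzaldehyde
Product: 16 4-(benzyloxy)-2-hydroxy-6-methylbenzaldehyde
Conditions: BnBr (1.05 eq), NaHCO3, MeCN, 80 °C
Reagents that add atoms: benzyl bromide, BrCc1ccccc1
Why: Regioselective Williamson etherification, since the 2-hydroxyl is held in a hydrogen bond to the aldehyde and is not alkylated under the weak base.

Step 11
Reactants: 16 4-(benzyloxy)-2-hydroxy-6-methylbenzaldehyde
Product: 17 4-(benzyloxy)-2-methoxy-6-methylbenzaldehyde (DAr-CHO)
Conditions: MeI, K2CO3, DMF, 40 °C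
Reagents that add atoms: iodomethane, CI
Why: Williamson methylation of the remaining chelated phenol under the stronger carbonate/DMF conditions.

Step 12
Reactants: 15 3-LB-4-methoxy-6-methyl-2H-pyran-2-one; 17 4-(benzyloxy)-2-methoxy-6-methylbenzaldehyde
Product: 19 (±)-6-[2-DAr-2-hydroxyethyl]-3-LB-4-methoxy-2H-pyran-2-one, via lithiated pyrone 18 (not isolated)
Conditions: LiN(iPr)2 (1.1 eq), THF, −78 °C; then 17 (1.3 eq), −78 °C; AcOH quench at −78 °C
Reagents that add atoms: lithium diisopropylamide, [Li]N(C(C)C)C(C)C (lithium, held only in 18)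
Why: Vinylogous deprotonation of the 6-methyl group (C3 is blocked) and aldol-type addition of the anion to the non-enolisable aldehyde; the carbinol centre forms without control (racemic) and is removed in step 13.

Step 13
Reactants: 19 (±)-6-[2-DAr-2-hydroxyethyl]-3-LB-4-methoxy-2H-pyran-2-one
Product: 20 6-[2-DAr-2-oxoethyl]-3-LB-4-methoxy-2H-pyran-2-one
Conditions: Dess–Martin periodinane (1.3 eq), NaHCO3, CH2Cl2, 0 °C to rt
Reagents that add atoms: none
Why: Dess–Martin oxidation of the secondary benzylic alcohol under buffered, non-basic conditions should avoid retro-aldol cleavage and dehydration to a styrylpyrone.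

Step 14
Reactants: 20 6-[2-DAr-2-oxoethyl]-3-LB-4-methoxy-2H-pyran-2-one
Product: 22 (DAr)(3-LB-2,6-dihydroxy-4-methoxyphenyl)methanone (pentabenzyl ether of the target), via ring-opened methyl ester 21 (not isolated)
Conditions: Mg(OMe)2 (10 eq, solution in MeOH), MeOH/THF, reflux, N2; then cold 1 M HCl
Reagents that add atoms: magnesium methoxide, C[O-].C[O-].[Mg+2] (its methoxy group is held only in 21 and leaves again as methanol)
Why: Magnesium-bound methoxide adds to the lactone carbonyl (pyrone C2) and opens the ring to methyl ester 21, whose 5,7-diketone is held by magnesium as its enolate; the methylene between the two ketones then attacks the ester carbon in a Claisen (Dieckmann-type) condensation, methanol leaves, and tautomerisation makes ring C aromatic, so the sequence is irreversible. The closest known reaction is the magnesium methoxide recyclisation of 6-(2-oxoalkyl)- and 6-phenacyl-4-methoxy-2-pyrones to 2,6-dihydroxy-4-methoxyphenyl ketones, and only the size of the substituents is new here. Ring C closes in a 6-exo-trig mode, and the enol ether geometry inherited from the pyrone ring holds the ester and the nucleophilic carbon on the same side of the double bond. No stereocentre is formed. The step needs Claisen closure to win over aldol closure onto the aryl ketone, O-cyclisation to a 4-pyrone and retro-Claisen cleavage of the diketone: the ester α-carbon is a fully substituted enol ether carbon that could not aromatise after an aldol step, magnesium chelation keeps the diketone a carbon nucleophile and tempers free methoxide, and the crowded ring D ketone is a poor electrophile. The left half should stay out of the reaction because ring B carries no free phenol that could set off loss of the benzylic bridge in base.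

Step 15
Reactants: 22 (DAr)(3-LB-2,6-dihydroxy-4-methoxyphenyl)methanone
Product: 23 {3-[3-(2,4-dihydroxy-6-methylbenzoyl)-2,4-dihydroxy-6-methoxybenzyl]-2,6-dihydroxy-4-methoxyphenyl}(4-hydroxy-2-methoxy-6-methylphenyl)methanone (CNP0596095.0)
Conditions: H2 (1 atm), 10% Pd/C, EtOAc/MeOH, rt
Reagents that add atoms: none
Why: Hydrogenolysis of the five benzyl aryl ethers over palladium on carbon in neutral solvent should leave the chelated, tetra-ortho-substituted diaryl ketones and the diarylmethane bridge untouched.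

**Compound list**

1 | 5-methoxyresorcinol | COc1cc(O)cc(O)c1 | starting material
2 | 1-methoxy-3,5-bis(methoxymethoxy)benzene | COCOc1cc(OC)cc(OCOC)c1 | intermediate
3 | 2,4-dihydroxy-6-methylbenzaldehyde | Cc1cc(O)cc(O)c1C=O | starting material
4 | 2,4-bis(benzyloxy)-6-methylbenzaldehyde | Cc1cc(OCc2ccccc2)cc(OCc2ccccc2)c1C=O | intermediate
5 | [4-methoxy-2,6-bis(methoxymethoxy)phenyl]lithium | [Li]c1c(OCOC)cc(OC)cc1OCOC | intermediate (not isolated)
6 | (±)-[2,4-bis(benzyloxy)-6-methylphenyl][4-methoxy-2,6-bis(methoxymethoxy)phenyl]methanol | COCOc1cc(OC)cc(OCOC)c1C(O)c1c(C)cc(OCc2ccccc2)cc1OCc1ccccc1 | intermediate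
7 | [2,4-bis(benzyloxy)-6-methylphenyl][4-methoxy-2,6-bis(methoxymethoxy)phenyl]methanone | COCOc1cc(OC)cc(OCOC)c1C(=O)c1c(C)cc(OCc2ccccc2)cc1OCc1ccccc1 | intermediate
8 | [2,4-bis(benzyloxy)-6-methylphenyl](2,6-dihydroxy-4-methoxyphenyl)methanone | COc1cc(O)c(C(=O)c2c(C)cc(OCc3ccccc3)cc2OCc2ccccc2)c(O)c1 | intermediate
9 | N-{3-[2,4-bis(benzyloxy)-6-methylbenzoyl]-2,4-dihydroxy-6-methoxybenzylidene}-N-methylmethanaminium chloride | COc1cc(O)c(C(=O)c2c(C)cc(OCc3ccccc3)cc2OCc2ccccc2)c(O)c1C=[N+](C)C.[Cl-] | intermediate (not isolated)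
10 | 3-[2,4-bis(benzyloxy)-6-methylbenzoyl]-2,4-dihydroxy-6-methoxybenzaldehyde | COc1cc(O)c(C(=O)c2c(C)cc(OCc3ccccc3)cc2OCc2ccccc2)c(O)c1C=O | intermediate
11 | 2,4-bis(benzyloxy)-3-[2,4-bis(benzyloxy)-6-methylbenzoyl]-6-methoxybenzaldehyde (LB-CHO) | COc1cc(OCc2ccccc2)c(C(=O)c2c(C)cc(OCc3ccccc3)cc2OCc2ccccc2)c(OCc2ccccc2)c1C=O | intermediate
12 | triacetic acid lactone (4-hydroxy-6-methyl-2H-pyran-2-one) | CC1=CC(O)=CC(=O)O1 | starting material
13 | 3-(LB-ylidene)-6-methyl-2H-pyran-2,4(3H)-dione, i.e. the 3-arylmethylidene dione from 11 and 12 (alkene geometry not defined) | COc1cc(OCc2ccccc2)c(C(=O)c2c(C)cc(OCc3ccccc3)cc2OCc2ccccc2)c(OCc2ccccc2)c1C=C1C(=O)C=C(C)OC1=O | intermediate (not isolated)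
14 | 3-LB-4-hydroxy-6-methyl-2H-pyran-2-one | COc1cc(OCc2ccccc2)c(C(=O)c2c(C)cc(OCc3ccccc3)cc2OCc2ccccc2)c(OCc2ccccc2)c1CC1=C(O)C=C(C)OC1=O | intermediate
15 | 3-LB-4-methoxy-6-methyl-2H-pyran-2-one | COc1cc(OCc2ccccc2)c(C(=O)c2c(C)cc(OCc3ccccc3)cc2OCc2ccccc2)c(OCc2ccccc2)c1CC1=C(OC)C=C(C)OC1=O | intermediate
16 | 4-(benzyloxy)-2-hydroxy-6-methylbenzaldehyde | Cc1cc(OCc2ccccc2)cc(O)c1C=O | intermediate
17 | 4-(benzyloxy)-2-methoxy-6-methylbenzaldehyde (DAr-CHO) | Cc1cc(OCc2ccccc2)cc(OC)c1C=O | intermediate
18 | 3-LB-6-(lithiomethyl)-4-methoxy-2H-pyran-2-one | COc1cc(OCc2ccccc2)c(C(=O)c2c(C)cc(OCc3ccccc3)cc2OCc2ccccc2)c(OCc2ccccc2)c1CC1=C(OC)C=C(C[Li])OC1=O | intermediate (not isolated)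
19 | (±)-6-[2-DAr-2-hydroxyethyl]-3-LB-4-methoxy-2H-pyran-2-one | COc1cc(OCc2ccccc2)c(C(=O)c2c(C)cc(OCc3ccccc3)cc2OCc2ccccc2)c(OCc2ccccc2)c1CC1=C(OC)C=C(CC(O)c2c(C)cc(OCc3ccccc3)cc2OC)OC1=O | intermediate
20 | 6-[2-DAr-2-oxoethyl]-3-LB-4-methoxy-2H-pyran-2-one (key-step precursor) | COc1cc(OCc2ccccc2)c(C(=O)c2c(C)cc(OCc3ccccc3)cc2OCc2ccccc2)c(OCc2ccccc2)c1CC1=C(OC)C=C(CC(=O)c2c(C)cc(OCc3ccccc3)cc2OC)OC1=O | intermediate
21 | methyl (2E)-7-DAr-2-LB-3-methoxy-5,7-dioxohept-2-enoate | COC(=O)/C(Cc1c(OC)cc(OCc2ccccc2)c(C(=O)c2c(C)cc(OCc3ccccc3)cc2OCc2ccccc2)c1OCc1ccccc1)=C(/OC)CC(=O)CC(=O)c1c(C)cc(OCc2ccccc2)cc1OC | intermediate (not isolated)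
22 | (DAr)(3-LB-2,6-dihydroxy-4-methoxyphenyl)methanone (pentabenzyl ether of the target) | COc1cc(O)c(C(=O)c2c(C)cc(OCc3ccccc3)cc2OC)c(O)c1Cc1c(OC)cc(OCc2ccccc2)c(C(=O)c2c(C)cc(OCc3ccccc3)cc2OCc2ccccc2)c1OCc1ccccc1 | intermediate
23 | {3-[3-(2,4-dihydroxy-6-methylbenzoyl)-2,4-dihydroxy-6-methoxybenzyl]-2,6-dihydroxy-4-methoxyphenyl}(4-hydroxy-2-methoxy-6-methylphenyl)methanone (CNP0596095.0) | COc1cc(O)c(C(=O)c2c(C)cc(O)cc2O)c(O)c1Cc1c(OC)cc(O)c(C(=O)c2c(C)cc(O)cc2OC)c1O | target

**Step count**

Total: 15 steps. Longest linear sequence: 12 steps (steps 1, 3, 4, 5, 6, 7, 8, 9, 12, 13, 14, 15, from 5-methoxyresorcinol).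

**Steps most likely to fail**

1. Step 14 (key step). After methanolysis, the benzyl group on the ester α-carbon may slow the 6-exo closure enough that the triketo ester closes through oxygen to a 4-pyrone, is cut at the 1,3-diketone by methoxide (retro-Claisen), or simply relactonises. The fallback builds ring C before the bridge, sets out from 11, 17 and 2, and comes back at 22. Aldehyde 11 would be reduced with NaBH4 (THF/MeOH, 0 °C; the hindered diaryl ketone should be left alone) to {2,4-bis(benzyloxy)-3-[2,4-bis(benzyloxy)-6-methylbenzoyl]-6-methoxyphenyl}methanol F1. In parallel, aryllithium 5 (from 2 as in step 3) would be added to 17 to give (±)-(DAr)[4-methoxy-2,6-bis(methoxymethoxy)phenyl]methanol F2, which Dess–Martin periodinane would oxidise to (DAr)[4-methoxy-2,6-bis(methoxymethoxy)phenyl]methanone F3, and HCl in MeOH/THF would unmask (DAr)(2,6-dihydroxy-4-methoxyphenyl)methanone F4. Acid-catalysed Friedel–Crafts benzylation (p-TsOH cat., CH2Cl2, 0 °C, F4 in excess) should then let the trialkoxybenzyl cation from F1 attack one of the two equivalent free carbons of the acylphloroglucinol ring of F4, giving 22.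

2. Step 8. Iminium and Knoevenagel formation at the di-ortho-substituted, electron-rich aldehyde may be slow, and conjugate addition of a second lactone to the alkylidene dione may outrun hydride transfer. The fallback replaces the condensation by an organolithium addition, sets out from 12 and 11, and comes back at 15 (it also bypasses the O-methylation of step 9). Lactone 12 would be methylated (Me2SO4, K2CO3, acetone) to 4-methoxy-6-methyl-2H-pyran-2-one F5. Kinetic lithiation of F5 at C3 (n-BuLi, THF, −78 °C) and addition to 11 should give (±)-3-[hydroxy(aryl)methyl]-4-methoxy-6-methyl-2H-pyran-2-one F6 (aryl = the ring of LB). Ionic deoxygenation of this doubly activated carbinol (Et3SiH, a few equivalents of TFA, CH2Cl2, −20 °C, where the twisted diaryl ketone should not be reduced) would give 15.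

3. Step 12. The amide base may also deprotonate the ortho-methyl group of ring A next to the left ketone, the addition to the hindered aldehyde may revert, and the adduct may dehydrate to a styrylpyrone on work-up. The fallback moves the strong-base step ahead of the union with the left half, sets out from 12 and 17 (with 11), and comes back at 19. The dianion of 12 (LiN(iPr)2, 2.2 eq, THF, −78 to 0 °C) would be added through its methyl carbon to 17 to give (±)-6-[2-DAr-2-hydroxyethyl]-4-hydroxy-2H-pyran-2-one F7. Reductive alkylation of F7 with 11 (L-proline, Hantzsch ester, as in step 8) should give (±)-6-[2-DAr-2-hydroxyethyl]-3-LB-4-hydroxy-2H-pyran-2-one F8. Me2SO4 and K2CO3 in acetone would then methylate only the acidic 4-hydroxyl to give 19.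

**Further compounds**

F1 | step 14 | {2,4-bis(benzyloxy)-3-[2,4-bis(benzyloxy)-6-methylbenzoyl]-6-methoxyphenyl}methanol | COc1cc(OCc2ccccc2)c(C(=O)c2c(C)cc(OCc3ccccc3)cc2OCc2ccccc2)c(OCc2ccccc2)c1CO
F2 | step 14 | (±)-[4-(benzyloxy)-2-methoxy-6-methylphenyl][4-methoxy-2,6-bis(methoxymethoxy)phenyl]methanol | COCOc1cc(OC)cc(OCOC)c1C(O)c1c(C)cc(OCc2ccccc2)cc1OC
F3 | step 14 | [4-(benzyloxy)-2-methoxy-6-methylphenyl][4-methoxy-2,6-bis(methoxymethoxy)phenyl]methanone | COCOc1cc(OC)cc(OCOC)c1C(=O)c1c(C)cc(OCc2ccccc2)cc1OC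
F4 | step 14 | [4-(benzyloxy)-2-methoxy-6-methylphenyl](2,6-dihydroxy-4-methoxyphenyl)methanone | COc1cc(O)c(C(=O)c2c(C)cc(OCc3ccccc3)cc2OC)c(O)c1
F5 | step 8 | 4-methoxy-6-methyl-2H-pyran-2-one | COC1=CC(=O)OC(C)=C1
F6 | step 8 | (±)-3-[{2,4-bis(benzyloxy)-3-[2,4-bis(benzyloxy)-6-methylbenzoyl]-6-methoxyphenyl}(hydroxy)methyl]-4-methoxy-6-methyl-2H-pyran-2-one | COc1cc(OCc2ccccc2)c(C(=O)c2c(C)cc(OCc3ccccc3)cc2OCc2ccccc2)c(OCc2ccccc2)c1C(O)C1=C(OC)C=C(C)OC1=O
F7 | step 12 | (±)-6-{2-[4-(benzyloxy)-2-methoxy-6-methylphenyl]-2-hydroxyethyl}-4-hydroxy-2H-pyran-2-one | COc1cc(OCc2ccccc2)cc(C)c1C(O)CC1=CC(O)=CC(=O)O1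
F8 | step 12 | (±)-6-{2-[4-(benzyloxy)-2-methoxy-6-methylphenyl]-2-hydroxyethyl}-3-{2,4-bis(benzyloxy)-3-[2,4-bis(benzyloxy)-6-methylbenzoyl]-6-methoxybenzyl}-4-hydroxy-2H-pyran-2-one | COc1cc(OCc2ccccc2)c(C(=O)c2c(C)cc(OCc3ccccc3)cc2OCc2ccccc2)c(OCc2ccccc2)c1CC1=C(O)C=C(CC(O)c2c(C)cc(OCc3ccccc3)cc2OC)OC1=O
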